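## Analysis of the target

The target, 4,6-dibromo-2-(3,5-dibromo-2-methoxyphenoxy)-3-methoxyphenol (17), is an achiral diaryl ether. It has no stereocentre and no configurationally stable axis, so the whole problem is one of constitution. Ring A is numbered A1 (ether carbon), A2 (OMe), A3 (Br), A4 (H), A5 (Br), A6 (H); ring B is numbered B1 (ether carbon), B2 (OH), B3 (Br), B4 (H), B5 (Br), B6 (OMe). The sensitive groups are the four aryl C–Br bonds and the free, electron-rich phenol at B2. The bromides rule out hydrogenolysis, zerovalent palladium and late organolithium chemistry, and the hydrogens A4 and B4 each lie between two bromines, which invites halogen migration under amide bases. Two things make the synthesis hard. The ether oxygen is flanked by three ortho oxygen substituents (A2, B2, B6), so an aryl C–O coupling would be hindered. The three peripheral oxygens must also be told apart: B6 and A2 methylated, B2 free. The bromine pattern itself is benign: on ring B both bromines are ortho/para to the B2 and B6 oxygens, and on ring A both are ortho/para to the A2 oxygen and meta to A1. The strategy rests on the A1/A2/A3 triad. Bromine A3 sits ortho to the A2 oxygen, exactly where the carboxyl group of a salicylate would be. Ring A can therefore be read as a 3-aryloxysalicylate whose carboxyl group is a placeholder for bromine, and such a salicylate can be assembled from a four-carbon unit that already carries the ether oxygen and a three-carbon unit.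

## Retrosynthetic reasoning

17 to 16: the B2 oxygen–benzyl bond is cut last. The benzyl group is what keeps B2 distinct from A2 throughout, and its removal has to be done by a Lewis acid and not by hydrogen, because of the four C–Br bonds.

16 to 15: the A2 oxygen–methyl bond is cut. In 15 the A2 hydroxyl is the only free OH in the molecule, so the forward methylation needs no selectivity.

15 to 13 (through 14): all four C–Br bonds are cut in one operation, and A3–Br is traced back to A3–CO2H. A5 and A3 are para and ortho to the A2 hydroxyl, and B3 and B5 are each ortho to one alkoxy group and para to the other. A4, A6 and B4 are meta to the strong donors. The gain is that no bromine has to survive base or Lewis acid, and that the carboxyl group marks A3 for ipso-substitution.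

13 to 12: a functional group change only; the acid comes from the methyl ester.

12 to 8 and 9: the bonds A1–A6 and A3–A4 are cut. Ring A divides into a four-carbon diene 8 (ester carbon, A3, A2, A1, with the aryloxy group on A1) and the symmetric three-carbon bis-acetal 9 (A4 to A6). Cutting here means the hindered ether oxygen is never formed at an aromatic carbon, and the symmetric partner removes any question of orientation. The forward step has to form two C–C bonds and aromatise; it passes through 10 and 11.

8 to 7 to 6: the two O–Si bonds are cut in turn. The forward reactions are enol silylation of the β-keto ester 6, then γ-deprotonation of 7 and silylation.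

6 to 4 and 5: the CH2–O bond is cut. The ether is made by an SN2 reaction at a primary carbon, which a hindered 2,6-dialkoxyphenoxide can still manage.

4 to 2 to 1 (through 3): the central oxygen of ring B is traced to a formyl carbon by oxidative aryl migration, and the flanking oxygen to a benzylated phenol. In 1 the formyl group already sits between the two oxygens, so the three oxygens of ring B are differentiated from the first step.

## Alternatives that were turned down

Alternative 1: Ring B is built instead of ring A, by cutting B2–B3 and B4–B5. The precursors are the trioxygenated silyl ketene acetal diene A1, which carries the finished dibrominated ring A on its central oxygen, and phenyl vinyl sulfoxide A2 as an acetylene equivalent. In the forward direction a Diels–Alder reaction, collapse of the mixed ketal to a carbonyl group and thermal loss of the sulfenic acid would aromatise to the phenol A3. Electrophilic dibromination ortho and para to the free B2 hydroxyl would then finish the target.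
- For: no protecting group is needed, the B2/B6 difference is written into the diene, and the orientation of the cycloaddition is irrelevant because both dienophile carbons end as CH. The end game is one step against four in the chosen route. On these points the alternative is stronger.
- Against: ring A must be brought in as the phenol A4. Its bromines are ortho/para to the methoxy group and meta to the hydroxyl, which is not what direct bromination of a 2-methoxyphenol gives, so A4 costs a sequence of its own.
- Against: A1 can only be reached by γ-deprotonation with a lithium amide in the presence of two aryl bromides that flank an acidic ring hydrogen, which invites halogen migration.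
- Against: A1 is a crowded, thermally fragile ketene acetal and A2 is a sluggish dienophile that needs prolonged heating, the conditions under which silyl ketene acetals rearrange.
- In its place the chosen route closes its ring between −78 °C and room temperature with a simple acetal, and introduces all four bromines after the last base and Lewis acid step.

Alternative 2: Ring B is again the ring that is made, by cutting B1–B2 of a symmetric cyclohexane-1,3-dione (B1–B2 and B1–B6 are equivalent there). Treating the keto ester A5 with base would form the enolate at the aryloxymethylene carbon, which attacks the ester in a Dieckmann-type closure to the dione A6.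
- For: the closure has only one six-membered option, the dione is symmetric, and a mono enol ether would distinguish B2 from B6 without a protecting group. After aromatisation the route would pass through A3 and the same one-step final bromination. These are real strengths.
- Against: ring B arrives four hydrogens short of aromatic. The dehydrogenation has to be done on a 2-aryloxy enol ether in the presence of aryl bromides, which excludes palladium-based methods and leaves multi-step functionalisation and elimination.
- Against: the awkward phenol A4 is needed again, the six-carbon chain of A5 has to be prepared, and the aryl bromides again travel through enolate chemistry.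
- Counting about four steps to A4, then alkylation, cyclisation, enol ether formation, aromatisation and bromination, it is not shorter than the chosen ten steps, and its least certain step comes late. The chosen strategy delivers the ring directly at the aromatic oxidation level.

Alternative 3: Ring A is built, as in the chosen route, but by a [4+2] cycloaddition, cutting A3–A4 and A5–A6. The amino silyloxy diene A7, about three steps from 4 (O-alkylation, aminomethylenation, enol silylation), would add A2. Loss of the amine and of the sulfenic acid from the cycloadduct would give the phenol A8. Bromination at A3, A5, B3 and B5, O-methylation and debenzylation would follow.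
- For: there is no ester, so no saponification and no reliance on an ipso-substitution; bromine A3 enters by ordinary ortho-bromination of a phenol. The route is about one step shorter. On these points it is stronger.
- Against: a diene of this type with a bulky 2,6-disubstituted aryloxy group on its central carbon is not well-charted. The aminomethylenation has to choose the aryloxy-bearing methylene over the methyl group. A2 is a weak dienophile, so heating is needed, and the double elimination can stall at an enone.
- In its place the chosen route uses a cyclocondensation documented for exactly this diene class, runs cold with a catalytic Lewis acid, and turns the extra ester into a positional marker for A3. The price is one more step and reliance on bromodecarboxylation, for which a fallback through the same phenol as A8 exists.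

Key step: step 6

Remark on the chemistry: 2-hydroxy-6-methoxybenzaldehyde (1) is taken as a purchasable starting material. Diene 8 is expected as a mixture of double-bond isomers and is drawn as the (1Z,3Z) form; its geometry is of no consequence because all four carbons become arene carbons.

## Route

Step 1
Reactants: 1 2-hydroxy-6-methoxybenzaldehyde
Product: 2 2-(benzyloxy)-6-methoxybenzaldehyde
Conditions: BnBr (1.1 equiv), K2CO3 (1.5 equiv), DMF, 50 °C
Reagents that add atoms: benzyl bromide, BrCc1ccccc1
Why: Williamson etherification of an ortho-hydroxybenzaldehyde; carbonate in DMF breaks the intramolecular hydrogen bond and the phenoxide displaces the benzylic bromide.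

Step 2
Reactants: 2 2-(benzyloxy)-6-methoxybenzaldehyde
Product: 4 2-(benzyloxy)-6-methoxyphenol, via aryl formate 3 (not isolated)
Conditions: mCPBA (1.3 equiv), CH2Cl2, 0 °C to rt; then K2CO3 (0.2 equiv), MeOH, rt
Reagents that add atoms: mCPBA, OOC(=O)c1cccc(Cl)c1
Why: Baeyer–Villiger (Dakin-type) oxidation: in the Criegee intermediate the electron-rich 2,6-dialkoxyaryl group migrates in preference to hydrogen and gives formate 3, which is methanolysed to the phenol. The hydroxyl arrives between the two alkoxy groups, as ring B requires.

Step 3
Reactants: 4 2-(benzyloxy)-6-methoxyphenol; 5 methyl 4-chloro-3-oxobutanoate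
Product: 6 methyl 4-[2-(benzyloxy)-6-methoxyphenoxy]-3-oxobutanoate
Conditions: NaH (2.2 equiv), THF/DMF, 0 °C; 5 (1.1 equiv), 0 °C to 50 °C; aq. NH4Cl
Reagents that add atoms: none
Why: Williamson ether synthesis at the primary chloride. One equivalent of base makes the phenoxide and the second holds 5 (and then 6) as the enolate, which shields the keto ester from self-condensation and carbonyl attack.

Step 4
Reactants: 6 methyl 4-[2-(benzyloxy)-6-methoxyphenoxy]-3-oxobutanoate
Product: 7 methyl (2Z)-4-[2-(benzyloxy)-6-methoxyphenoxy]-3-(trimethylsilyloxy)but-2-enoate
Conditions: Me3SiCl (1.5 equiv), Et3N (1.6 equiv), toluene, rt, 48–72 h; filtration under argon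
Reagents that add atoms: chlorotrimethylsilane, C[Si](C)(C)Cl
Why: O-silylation of the β-keto ester enol under soft enolisation; the crude silyl enol ether is used directly.

Step 5
Reactants: 7 methyl (2Z)-4-[2-(benzyloxy)-6-methoxyphenoxy]-3-(trimethylsilyloxy)but-2-enoate
Product: 8 4-[2-(benzyloxy)-6-methoxyphenoxy]-1-methoxy-1,3-bis(trimethylsilyloxy)buta-1,3-diene
Conditions: LiN(iPr)2 (1.5 equiv, commercial solution), THF, −78 °C; Me3SiCl (1.5 equiv), −78 °C to rt; non-aqueous work-up (hexane, filtration)
Reagents that add atoms: chlorotrimethylsilane, C[Si](C)(C)Cl
Why: γ-Deprotonation of the vinylogous ester, helped by the aryloxy group on the γ-carbon, gives the dienolate, which is silylated on oxygen to the 1,3-bis(silyloxy)diene (Chan-type diene). LiN(iPr)2 is not basic enough to touch the benzyl ether.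

Step 6
Reactants: 8 4-[2-(benzyloxy)-6-methoxyphenoxy]-1-methoxy-1,3-bis(trimethylsilyloxy)buta-1,3-diene; 9 1,1,3,3-tetramethoxypropane
Product: 12 methyl 3-[2-(benzyloxy)-6-methoxyphenoxy]-2-hydroxybenzoate, via open-chain adduct 10 (not isolated), via dimethoxycyclohexanone 11 (not isolated)
Conditions: 9 (1.5 equiv), Me3SiOTf (0.1–0.3 equiv), CH2Cl2, −78 °C to rt, 12 h; then 10% aq. HCl
Reagents that add atoms: none
Why: Me3SiOTf ionises one acetal of 9 to a methoxycarbenium ion, which the aryloxy-bearing terminal carbon of 8 (the future A1) attacks in a vinylogous Mukaiyama-type addition, forming A1–A6 and giving 10. The second acetal is then ionised and the central carbon (the future A3), still a silyl enol ether, closes ring A by a 6-(enolendo)-exo-trig attack on the oxocarbenium ion, forming A3–A4 and giving 11. Two β-eliminations of methanol and enolisation then aromatise 11 to the hydrogen-bonded salicylate 12, which makes the sequence irreversible. The closest known reaction type is the Lewis-acid-mediated formal [3+3] cyclocondensation of 1,3-bis(silyloxy)buta-1,3-dienes, 4-aryloxy-substituted ones included, with 9 to give salicylates. No stereocentre survives, so the mixtures of isomers in 8, 10 and 11 do not matter. Because 9 is symmetric, the constitution of 12 is fixed whichever carbon of 8 reacts first, and the diene skeleton forces the phenol oxygen to lie between the ester and the aryloxy group. What the step needs is ring closure of 10 faster than addition of a second diene; the six-membered transition state, the excess of 9 and slow warming secure this. The benzyl and methyl ethers are inert to a catalytic silyl triflate at these temperatures.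

Step 7
Reactants: 12 methyl 3-[2-(benzyloxy)-6-methoxyphenoxy]-2-hydroxybenzoate
Product: 13 3-[2-(benzyloxy)-6-methoxyphenoxy]-2-hydroxybenzoic acid
Conditions: NaOH (4 equiv), MeOH/H2O, 65 °C; then aq. HCl to pH 2
Reagents that add atoms: sodium hydroxide, [Na+].[OH-]
Why: Saponification by acyl–oxygen cleavage; heating is needed because the salicylate phenoxide forms first and slows attack at the ester. Both ethers are stable to aqueous base.

Step 8
Reactants: 13 3-[2-(benzyloxy)-6-methoxyphenoxy]-2-hydroxybenzoic acid
Product: 15 2,4-dibromo-6-[2-(benzyloxy)-3,5-dibromo-6-methoxyphenoxy]phenol, via tribromo acid 14 (not isolated)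
Conditions: Br2 (4.4 equiv), NaOAc (6 equiv), AcOH/H2O, 0 °C to 40 °C, dark; then aq. NaHSO3
Reagents that add atoms: bromine, BrBr
Why: Electrophilic aromatic bromination at B3 and B5 (each ortho to one alkoxy group and para to the other) and at A5 (para to the A2 hydroxyl) gives 14. The last equivalent attacks A3 ipso, ortho to the phenol, and loss of CO2 from the carboxylate restores the arene (bromodecarboxylation of a salicylic acid, as in the conversion of salicylic acid into 2,4,6-tribromophenol). NaOAc keeps the carboxylate present and stops HBr from cleaving the benzyl ether; A4, A6 and B4 are meta to the strong donors and should be left alone.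

Step 9
Reactants: 15 2,4-dibromo-6-[2-(benzyloxy)-3,5-dibromo-6-methoxyphenoxy]phenol
Product: 16 1-(benzyloxy)-4,6-dibromo-2-(3,5-dibromo-2-methoxyphenoxy)-3-methoxybenzene
Conditions: MeI (2 equiv), K2CO3 (2 equiv), DMF, rt to 40 °C
Reagents that add atoms: iodomethane, CI
Why: Williamson O-methylation of an acidic dibromophenol; it is the only hydroxyl in the molecule, so no selectivity is required.

Step 10
Reactants: 16 1-(benzyloxy)-4,6-dibromo-2-(3,5-dibromo-2-methoxyphenoxy)-3-methoxybenzene
Product: 17 4,6-dibromo-2-(3,5-dibromo-2-methoxyphenoxy)-3-methoxyphenol
Conditions: BCl3 (2.5 equiv), C6HMe5 (3 equiv), CH2Cl2, −78 °C; then H2O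
Reagents that add atoms: none
Why: Lewis-acid debenzylation: BCl3 coordinates the benzyl ether oxygen and the benzyl cation is transferred to pentamethylbenzene by Friedel–Crafts capture. At −78 °C the aryl methyl ethers and C–Br bonds should stay intact; hydrogenolysis is avoided because of the four bromines.

## Compound list

1 | 2-hydroxy-6-methoxybenzaldehyde | COc1cccc(O)c1C=O | starting material
2 | 2-(benzyloxy)-6-methoxybenzaldehyde | COc1cccc(OCc2ccccc2)c1C=O | intermediate
3 | 2-(benzyloxy)-6-methoxyphenyl formate | COc1cccc(OCc2ccccc2)c1OC=O | intermediate (not isolated)
4 | 2-(benzyloxy)-6-methoxyphenol | COc1cccc(OCc2ccccc2)c1O | intermediate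
5 | methyl 4-chloro-3-oxobutanoate (methyl 4-chloroacetoacetate) | COC(=O)CC(=O)CCl | starting material
6 | methyl 4-[2-(benzyloxy)-6-methoxyphenoxy]-3-oxobutanoate | COC(=O)CC(=O)COc1c(OC)cccc1OCc1ccccc1 | intermediate
7 | methyl (2Z)-4-[2-(benzyloxy)-6-methoxyphenoxy]-3-(trimethylsilyloxy)but-2-enoate | COC(=O)/C=C(\O[Si](C)(C)C)COc1c(OC)cccc1OCc1ccccc1 | intermediate
8 | (1Z,3Z)-4-[2-(benzyloxy)-6-methoxyphenoxy]-1-methoxy-1,3-bis(trimethylsilyloxy)buta-1,3-diene | CO/C(O[Si](C)(C)C)=C/C(O[Si](C)(C)C)=C/Oc1c(OC)cccc1OCc1ccccc1 | intermediate
9 | 1,1,3,3-tetramethoxypropane | COC(OC)CC(OC)OC | starting material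
10 | methyl 4-[2-(benzyloxy)-6-methoxyphenoxy]-5,7,7-trimethoxy-3-(trimethylsilyloxy)hept-2-enoate (mixture of stereoisomers) | COC(=O)C=C(O[Si](C)(C)C)C(Oc1c(OC)cccc1OCc1ccccc1)C(OC)CC(OC)OC | intermediate (not isolated)
11 | methyl 3-[2-(benzyloxy)-6-methoxyphenoxy]-4,6-dimethoxy-2-oxocyclohexane-1-carboxylate (mixture of stereoisomers) | COC(=O)C1C(OC)CC(OC)C(Oc2c(OC)cccc2OCc2ccccc2)C1=O | intermediate (not isolated)
12 | methyl 3-[2-(benzyloxy)-6-methoxyphenoxy]-2-hydroxybenzoate | COC(=O)c1cccc(Oc2c(OC)cccc2OCc2ccccc2)c1O | intermediate
13 | 3-[2-(benzyloxy)-6-methoxyphenoxy]-2-hydroxybenzoic acid | OC(=O)c1cccc(Oc2c(OC)cccc2OCc2ccccc2)c1O | intermediate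
14 | 3-[2-(benzyloxy)-3,5-dibromo-6-methoxyphenoxy]-5-bromo-2-hydroxybenzoic acid | OC(=O)c1cc(Br)cc(Oc2c(OC)c(Br)cc(Br)c2OCc2ccccc2)c1O | intermediate (not isolated)
15 | 2,4-dibromo-6-[2-(benzyloxy)-3,5-dibromo-6-methoxyphenoxy]phenol | Oc1c(Br)cc(Br)cc1Oc1c(OC)c(Br)cc(Br)c1OCc1ccccc1 | intermediate
16 | 1-(benzyloxy)-4,6-dibromo-2-(3,5-dibromo-2-methoxyphenoxy)-3-methoxybenzene | COc1c(Br)cc(Br)cc1Oc1c(OC)c(Br)cc(Br)c1OCc1ccccc1 | intermediate
17 | 4,6-dibromo-2-(3,5-dibromo-2-methoxyphenoxy)-3-methoxyphenol | COc1c(Br)cc(Br)cc1Oc1c(O)c(Br)cc(Br)c1OC | target

## Step count and least certain steps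

Total step count: 10. Longest linear sequence: 10 steps, from 1 to 17; 5 and 9 enter as purchased building blocks.

Step 6 (key step). The terminal carbon of 8 is crowded by the 2,6-disubstituted aryloxy group, so the first addition may be slow. Hydrolytic loss of the silyl groups back to 6, addition of a second diene to the open-chain adduct, or stalling before aromatisation could then compete.
Fallback: set out from 6 and build ring A by a Robinson-type annulation with a three-carbon partner one oxidation level lower.
- Conjugate addition of 6 to acrolein (Et3N cat., CH2Cl2, 0 °C) should give methyl 4-[2-(benzyloxy)-6-methoxyphenoxy]-3-oxo-2-(3-oxopropyl)butanoate F1; this forms A3–A4.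
- Intramolecular aldol condensation of the aryloxymethylene carbon onto the aldehyde (pyrrolidine/AcOH, toluene, water removal) should give methyl 3-[2-(benzyloxy)-6-methoxyphenoxy]-2-oxocyclohex-3-ene-1-carboxylate F2; this forms A1–A6.
- Dehydrogenation with DDQ (dioxane, 80 °C) would return to the route at 12.

Step 8. The ipso-substitution may stall after the three ordinary brominations, leaving incomplete decarboxylation. Over-bromination at A4 or A6, or acid-induced loss of the benzyl group, may set in if more forcing conditions are used.
Fallback: set out from 13 and separate the two events. Protodecarboxylation (Cu2O cat., 1,10-phenanthroline, quinoline/NMP, 170 °C) should give 2-[2-(benzyloxy)-6-methoxyphenoxy]phenol F3. Fourfold bromination (Br2, NaOAc, AcOH, rt) then places bromine ortho and para to the free A2 hydroxyl and at B3 and B5, and returns to the route at 15.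

Step 3. Displacement by a hindered phenoxide on an electrophile that is itself present as an enolate may be slow, so base-induced self-condensation of 5 could take over.
Fallback: set out from 4 and build the keto ester in two stages. O-Alkylation with methyl bromoacetate (K2CO3, acetone, reflux) should give methyl [2-(benzyloxy)-6-methoxyphenoxy]acetate F4. Crossed Claisen condensation with the lithium enolate of methyl acetate (LiN(iPr)2, MeOAc, 2.2 equiv, THF, −78 °C) returns to the route at 6.

Step 10. The methoxy groups at A2 and B6 each sit next to the ether oxygen and can chelate boron, so loss of a methyl ether alongside the benzyl group is the likeliest failure.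
Fallback: set out from 16 and cleave the benzyl ether by oxidation of its methylene group, not by C–O heterolysis. Radical bromination (NBS, 1.1 equiv, hν, PhCF3, rt) should give the α-bromobenzyl ether 1-[bromo(phenyl)methoxy]-4,6-dibromo-2-(3,5-dibromo-2-methoxyphenoxy)-3-methoxybenzene F5 (not isolated). Hydrolysis (H2O, NaHCO3) releases benzaldehyde and returns to the route at 17.

## Further compounds

F1 | step 6 | methyl 4-[2-(benzyloxy)-6-methoxyphenoxy]-3-oxo-2-(3-oxopropyl)butanoate (racemic) | COC(=O)C(CCC=O)C(=O)COc1c(OC)cccc1OCc1ccccc1
F2 | step 6 | methyl 3-[2-(benzyloxy)-6-methoxyphenoxy]-2-oxocyclohex-3-ene-1-carboxylate (racemic) | COC(=O)C1CCC=C(Oc2c(OC)cccc2OCc2ccccc2)C1=O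
F3 | step 8 | 2-[2-(benzyloxy)-6-methoxyphenoxy]phenol | Oc1ccccc1Oc1c(OC)cccc1OCc1ccccc1
F4 | step 3 | methyl [2-(benzyloxy)-6-methoxyphenoxy]acetate | COC(=O)COc1c(OC)cccc1OCc1ccccc1
F5 | step 10 | 1-[bromo(phenyl)methoxy]-4,6-dibromo-2-(3,5-dibromo-2-methoxyphenoxy)-3-methoxybenzene (racemic) | COc1c(Br)cc(Br)cc1Oc1c(OC)c(Br)cc(Br)c1OC(Br)c1ccccc1
A1 | alternative 1 | [2-(3,5-dibromo-2-methoxyphenoxy)-1,3-dimethoxybuta-1,3-dien-1-yl]oxy(trimethyl)silane (ketene acetal geometry not defined) | COC(=C)C(Oc1cc(Br)cc(Br)c1OC)=C(OC)O[Si](C)(C)C
A2 | alternative 1 | phenyl vinyl sulfoxide (racemic) | C=CS(=O)c1ccccc1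
A3 | alternative 1 | 2-(3,5-dibromo-2-methoxyphenoxy)-3-methoxyphenol | COc1cccc(O)c1Oc1cc(Br)cc(Br)c1OC
A4 | alternative 1 | 3,5-dibromo-2-methoxyphenol | COc1c(O)cc(Br)cc1Br
A5 | alternative 2 | methyl 6-(3,5-dibromo-2-methoxyphenoxy)-5-oxohexanoate | COC(=O)CCCC(=O)COc1cc(Br)cc(Br)c1OC
A6 | alternative 2 | 2-(3,5-dibromo-2-methoxyphenoxy)cyclohexane-1,3-dione | COc1c(Br)cc(Br)cc1OC1C(=O)CCCC1=O
A7 | alternative 3 | 2-[2-(benzyloxy)-6-methoxyphenoxy]-3-(tert-butyldimethylsilyloxy)-N,N-dimethylbuta-1,3-dien-1-amine (enamine geometry not defined) | CN(C)C=C(Oc1c(OC)cccc1OCc1ccccc1)C(=C)O[Si](C)(C)C(C)(C)C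
A8 | alternative 3 | 2-[2-(benzyloxy)-6-methoxyphenoxy]phenol | Oc1ccccc1Oc1c(OC)cccc1OCc1ccccc1
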